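The disconnection is the CH2–CH2 bond of the 2-chloroethyl chain on C5 of the benzene ring of the indane, chosen because that chain sits ortho to the oxygenated carbon on C6. In one operation the C5 methyl of an ortho-toluamide is lithiated and adds to formaldehyde, and the new hydroxyl is tied to the C6 carboxyl as a six-membered lactone. The lactone keeps C6 distinct from C4 and offers the chain oxygen for exchange by chloride. The precursor is a 2,2-dimethylindane carrying bromide at C4, methyl at C5 and a diethylcarboxamide at C6, reached by two regioselective electrophilic substitutions on 2,2,5-trimethylindane.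

Key step: step 5

Remark: locants are those of the indane in the target (C2 gem-dimethyl, C3a and C7a ring fusion, C4 acetoxymethyl, C5 2-chloroethyl, C6 butanoyloxymethyl, C7 hydrogen). Compounds 1–4 carry indanone names, in which the aryl methyl is on C6. The target has no stereocentre; the transient compounds 2 and 4 are racemic.

Step 1
Reactants: 1 6-methylindan-1-one
Product: 3 2,2,6-trimethylindan-1-one, via 2,6-dimethylindan-1-one 2 (not isolated)
Conditions: NaH (2.5 equiv), MeI (3 equiv), THF, 0 °C to rt
Reagents that add atoms: iodomethane, CI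
Why: Double enolate C-alkylation, in which NaH forms the enolate at C2 (the only enolisable carbon) twice and iodomethane methylates it each time, as is routine for indan-1-ones.

Step 2
Reactants: 3 2,2,6-trimethylindan-1-one
Product: 5 2,2,5-trimethylindane, via 2,2,6-trimethylindan-1-ol 4 (not isolated)
Conditions: Et3SiH (3 equiv), CF3CO2H, 55 °C
Reagents that add atoms: none
Why: Ionic hydrogenation of an aryl ketone, in which protonation and hydride transfer give benzylic alcohol 4, which ionises in the acid to a benzylic cation that takes a second hydride; no other reducible group is present.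

Step 3
Reactants: 5 2,2,5-trimethylindane; 6 diethylamine
Product: 8 N,N-diethyl-2,2,5-trimethylindane-6-carboxamide, via 2,2,5-trimethylindane-6-carbonyl chloride 7 (not isolated)
Conditions: (COCl)2 (2 equiv), AlCl3 (1.1 equiv), CH2Cl2, −10 to 0 °C; cold aq. HCl wash; then Et2NH (4 equiv), CH2Cl2, 0 °C to rt
Reagents that add atoms: oxalyl chloride, O=C(Cl)C(=O)Cl
Why: Friedel–Crafts chlorocarbonylation followed by amide formation, in which the electrophile from oxalyl chloride and AlCl3 should enter at C6, the one free position that is ortho to the C5 methyl, para to the C3a alkyl branch and open on one side (the position at which 1,2,4-trimethylbenzene is acylated), loss of CO leaves aroyl chloride 7, and diethylamine converts it into the amide.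

Step 4
Reactants: 8 N,N-diethyl-2,2,5-trimethylindane-6-carboxamide
Product: 9 4-bromo-N,N-diethyl-2,2,5-trimethylindane-6-carboxamide
Conditions: NBS (1.05 equiv), CF3CO2H/H2SO4, rt, dark
Reagents that add atoms: N-bromosuccinimide, O=C1CCC(=O)N1Br
Why: Electrophilic aromatic bromination, which should go to C4 because C4 is ortho to two alkyl groups (C5 methyl and C3a) and meta to the carboxamide, whereas C7 has one ortho alkyl group and lies ortho to the deactivating carboxamide; the acidic ionic medium leaves the benzylic positions untouched.

Step 5
Reactants: 9 4-bromo-N,N-diethyl-2,2,5-trimethylindane-6-carboxamide; 10 formaldehyde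
Product: 13 5-bromo-7,7-dimethyl-3,4,7,8-tetrahydrocyclopenta[g]isochromen-1(6H)-one, via 4-bromo-N,N-diethyl-5-(lithiomethyl)-2,2-dimethylindane-6-carboxamide 11 (not isolated), via 4-bromo-N,N-diethyl-5-(2-hydroxyethyl)-2,2-dimethylindane-6-carboxamide 12 (not isolated)
Conditions: LiN(iPr)2 (commercial solution, 1.3 equiv), THF, −78 °C; HCHO gas (from cracked paraformaldehyde, excess), −78 to 0 °C; aq. NH4Cl; then TsOH·H2O (1.2 equiv), toluene, reflux
Reagents that add atoms: none
Why: LiN(iPr)2 removes a proton from the C5 methyl of 9 to give benzylic lithium 11, whose charge is spread into the C6 carboxamide while lithium sits on the amide oxygen; 11 attacks the carbon of formaldehyde 10, which forms the CH2–CH2 bond of the chain, and protonation gives alcohol 12. Heating crude 12 with TsOH lets the new hydroxyl add to the protonated C6 amide carbon and expel diethylamine, which closes the lactone ring in a 6-exo-trig acyl substitution. The closest known reaction type is the lateral lithiation of ortho-toluamides with trapping by aldehydes and acid lactonisation to 3,4-dihydroisocoumarins. No stereocentre is formed. The step needs deprotonation at the C5 methyl only, which is secured because anions at C7 and at the C1 and C3 methylenes would lack conjugation with the carboxamide, and a lithium amide does not exchange the C4 bromide. That bromide has C3a and C5 as neighbours and so no ortho hydrogen, cannot give an aryne, and stays as the handle for the C4 carbon.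

Step 6
Reactants: 13 5-bromo-7,7-dimethyl-3,4,7,8-tetrahydrocyclopenta[g]isochromen-1(6H)-one
Product: 15 methyl 4-bromo-5-(2-chloroethyl)-2,2-dimethylindane-6-carboxylate, via 4-bromo-5-(2-chloroethyl)-2,2-dimethylindane-6-carbonyl chloride 14 (not isolated)
Conditions: SOCl2 (neat), ZnCl2 (cat.), reflux; evaporate; then MeOH, 0 °C to rt
Reagents that add atoms: thionyl chloride, O=S(Cl)Cl; methanol, CO
Why: Lactone opening by alkyl–oxygen cleavage, in which ZnCl2-assisted acyl activation by SOCl2 lets chloride displace the carboxylate oxygen at the primary CH2 in an SN2 step (as in the known conversion of benzo-fused and aliphatic lactones into chloroalkyl acid chlorides), and methanol then esterifies acid chloride 14.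

Step 7
Reactants: 15 methyl 4-bromo-5-(2-chloroethyl)-2,2-dimethylindane-6-carboxylate
Product: 16 [4-bromo-5-(2-chloroethyl)-2,2-dimethylindan-6-yl]methanol
Conditions: iBu2AlH (2.5 equiv), CH2Cl2, −78 to 0 °C; aq. KNaC4H4O6 (potassium sodium tartrate)
Reagents that add atoms: none
Why: Ester reduction with iBu2AlH, in which two hydrides take the benzoate to the benzylic alcohol at low temperature, where the aryl bromide and the primary alkyl chloride are inert and the aluminium alkoxide should not displace the chloride.

Step 8
Reactants: 16 [4-bromo-5-(2-chloroethyl)-2,2-dimethylindan-6-yl]methanol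
Product: 17 [4-bromo-5-(2-chloroethyl)-2,2-dimethylindan-6-yl]methyl butanoate
Conditions: (PrCO)2O (1.3 equiv), pyridine, DMAP (cat.), CH2Cl2, 0 °C to rt
Reagents that add atoms: butyric anhydride, CCCC(=O)OC(=O)CCC
Why: DMAP-catalysed acylation of a primary benzylic alcohol with an anhydride, fast enough under mild base that the neutral hydroxyl should not close onto the chloroethyl carbon.

Step 9
Reactants: 17 [4-bromo-5-(2-chloroethyl)-2,2-dimethylindan-6-yl]methyl butanoate
Product: 18 [5-(2-chloroethyl)-4-(hydroxymethyl)-2,2-dimethylindan-6-yl]methyl butanoate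
Conditions: Bu3SnCH2OH (1.5 equiv), Pd(PPh3)4 (10 mol%), 1,4-dioxane, 100 °C
Reagents that add atoms: (tributylstannyl)methanol, CCCC[Sn](CCCC)(CCCC)CO
Why: Stille cross-coupling, in which zerovalent palladium inserts into the C4–Br bond, the hydroxymethyl group is transferred from tin in preference to butyl, and reductive elimination gives the benzylic alcohol under neutral conditions that leave the butyrate and the alkyl chloride alone.

Step 10
Reactants: 18 [5-(2-chloroethyl)-4-(hydroxymethyl)-2,2-dimethylindan-6-yl]methyl butanoate
Product: 19 [4-(acetoxymethyl)-5-(2-chloroethyl)-2,2-dimethylindan-6-yl]methyl butanoate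
Conditions: Ac2O (1.5 equiv), pyridine, DMAP (cat.), CH2Cl2, rt
Reagents that add atoms: acetic anhydride, CC(=O)OC(C)=O
Why: DMAP-catalysed acetylation of the one remaining primary alcohol; the butyrate on the C6 carbinol is already in place, so the two esters cannot be interchanged.

Compound list
1 | 6-methylindan-1-one | Cc1ccc2c(c1)C(=O)CC2 | starting material
2 | 2,6-dimethylindan-1-one (racemic) | Cc1ccc2c(c1)C(=O)C(C)C2 | intermediate
3 | 2,2,6-trimethylindan-1-one | Cc1ccc2c(c1)C(=O)C(C)(C)C2 | intermediate
4 | 2,2,6-trimethylindan-1-ol (racemic) | Cc1ccc2c(c1)C(O)C(C)(C)C2 | intermediate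
5 | 2,2,5-trimethylindane | Cc1ccc2c(c1)CC(C)(C)C2 | intermediate
6 | diethylamine | CCNCC | starting material
7 | 2,2,5-trimethylindane-6-carbonyl chloride | O=C(Cl)c1cc2c(cc1C)CC(C)(C)C2 | intermediate
8 | N,N-diethyl-2,2,5-trimethylindane-6-carboxamide | CCN(CC)C(=O)c1cc2c(cc1C)CC(C)(C)C2 | intermediate
9 | 4-bromo-N,N-diethyl-2,2,5-trimethylindane-6-carboxamide | CCN(CC)C(=O)c1cc2c(c(Br)c1C)CC(C)(C)C2 | intermediate
10 | formaldehyde | C=O | starting material
11 | 4-bromo-N,N-diethyl-5-(lithiomethyl)-2,2-dimethylindane-6-carboxamide | [Li]Cc1c(Br)c2c(cc1C(=O)N(CC)CC)CC(C)(C)C2 | intermediate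
12 | 4-bromo-N,N-diethyl-5-(2-hydroxyethyl)-2,2-dimethylindane-6-carboxamide | CCN(CC)C(=O)c1cc2c(c(Br)c1CCO)CC(C)(C)C2 | intermediate
13 | 5-bromo-7,7-dimethyl-3,4,7,8-tetrahydrocyclopenta[g]isochromen-1(6H)-one (lactone from the C6 carboxyl to the C5 hydroxyethyl group, bromide at C4) | O=C1OCCc2c(Br)c3CC(C)(C)Cc3cc21 | intermediate
14 | 4-bromo-5-(2-chloroethyl)-2,2-dimethylindane-6-carbonyl chloride | O=C(Cl)c1cc2c(c(Br)c1CCCl)CC(C)(C)C2 | intermediate
15 | methyl 4-bromo-5-(2-chloroethyl)-2,2-dimethylindane-6-carboxylate | COC(=O)c1cc2c(c(Br)c1CCCl)CC(C)(C)C2 | intermediate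
16 | [4-bromo-5-(2-chloroethyl)-2,2-dimethylindan-6-yl]methanol | OCc1cc2c(c(Br)c1CCCl)CC(C)(C)C2 | intermediate
17 | [4-bromo-5-(2-chloroethyl)-2,2-dimethylindan-6-yl]methyl butanoate | CCCC(=O)OCc1cc2c(c(Br)c1CCCl)CC(C)(C)C2 | intermediate
18 | [5-(2-chloroethyl)-4-(hydroxymethyl)-2,2-dimethylindan-6-yl]methyl butanoate | CCCC(=O)OCc1cc2c(c(CO)c1CCCl)CC(C)(C)C2 | intermediate
19 | [4-(acetoxymethyl)-5-(2-chloroethyl)-2,2-dimethylindan-6-yl]methyl butanoate | CCCC(=O)OCc1cc2c(c(COC(C)=O)c1CCCl)CC(C)(C)C2 | target

Total step count: 10. Longest linear sequence: 10 steps (the route is fully linear from 1).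

Steps most likely to fail

Step 9. Insertion of zerovalent palladium into the C4–Br bond, which is flanked by the C3 methylene and the C5 chain, may be slow. Butyl transfer from tin, protodebromination, or closure of the new benzylic hydroxyl onto the chloroethyl carbon could then overtake the coupling. The fallback sets out from 17 and brings in the C4 carbon as a vinyl group. Suzuki–Miyaura coupling with CH2=CHBF3K (Pd(OAc)2, SPhos, K3PO4, toluene/water, 80 °C) should give [5-(2-chloroethyl)-2,2-dimethyl-4-vinylindan-6-yl]methyl butanoate F1. Ozonolysis (O3, CH2Cl2, −78 °C, then Me2S) should cut the alkene to [5-(2-chloroethyl)-4-formyl-2,2-dimethylindan-6-yl]methyl butanoate F2. NaBH4 in MeOH at 0 °C, which spares both the butyrate and the alkyl chloride, should reduce F2 to the alcohol, and the route is rejoined at 18.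

Step 5. Gaseous formaldehyde may polymerise before it meets the benzylic anion, or mass transfer of the gas at −78 °C may be poor, so that the anion is quenched or condenses with unreacted amide. The fallback sets out from 9 and uses a liquid one-carbon electrophile at the aldehyde oxidation level. The same lithiation followed by DMF at −78 °C should give, after aqueous work-up, 4-bromo-N,N-diethyl-2,2-dimethyl-5-(2-oxoethyl)indane-6-carboxamide F3. Immediate reduction of F3 with NaBH4 in EtOH at 0 °C should give the hydroxyethyl amide, so the route comes back at 12, which is then lactonised with TsOH in toluene to 13 as in step 5.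

Step 6. Alkyl–oxygen cleavage of the aryl lactone by chloride may be incomplete, or the ring may close again during the methanol quench, returning lactone. The fallback sets out from 13 and opens the ring at the acyl carbon instead. KOH in MeOH/water should give potassium 4-bromo-5-(2-hydroxyethyl)-2,2-dimethylindane-6-carboxylate F4. After evaporation, MeI in DMF at rt should alkylate the carboxylate to methyl 4-bromo-5-(2-hydroxyethyl)-2,2-dimethylindane-6-carboxylate F5. F5 is taken on without delay through an Appel chlorination (PPh3, N-chlorosuccinimide, CH2Cl2, 0 °C), which should exchange the hydroxyl for chloride under neutral conditions, and the route is rejoined at 15.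

Further compounds
F1 | step 9 | [5-(2-chloroethyl)-2,2-dimethyl-4-vinylindan-6-yl]methyl butanoate | CCCC(=O)OCc1cc2c(c(C=C)c1CCCl)CC(C)(C)C2
F2 | step 9 | [5-(2-chloroethyl)-4-formyl-2,2-dimethylindan-6-yl]methyl butanoate | CCCC(=O)OCc1cc2c(c(C=O)c1CCCl)CC(C)(C)C2
F3 | step 5 | 4-bromo-N,N-diethyl-2,2-dimethyl-5-(2-oxoethyl)indane-6-carboxamide | CCN(CC)C(=O)c1cc2c(c(Br)c1CC=O)CC(C)(C)C2
F4 | step 6 | potassium 4-bromo-5-(2-hydroxyethyl)-2,2-dimethylindane-6-carboxylate | [K+].[O-]C(=O)c1cc2c(c(Br)c1CCO)CC(C)(C)C2
F5 | step 6 | methyl 4-bromo-5-(2-hydroxyethyl)-2,2-dimethylindane-6-carboxylate | COC(=O)c1cc2c(c(Br)c1CCO)CC(C)(C)C2
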